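The numbers of this flask were drawn at random within sensible limits; what happens was integrated by code.

Look at the late end first: once most of the D has reacted, what you can reckon is how D was shared between the road to D.J and the road to Q.

| setting | alpha | epsilon | theta | gamma |
|---|---|---|---|---|
| D | 0.20 M | 0.20 M | 0.20 M | 0.20 M |
| J | 0.100 M | 0.200 M | 0.400 M | 0.800 M |
| time | 2.5 min | 2.5 min | 2.5 min | 2.5 min |

    D + J → D.J (k1 = 0.0088 /M/s)
    D + 2 J → Q (k2 = 0.13 /M²/s)
    D + D.J → D.D.J (k3 = 0.013 /M/s)
    2 D → D2 (k4 = 3.2 × 10⁻⁵ /M/s)
    D.J ⇌ L (K5 = 0.33, k5 = 0.0025 /s)

- percentages count the D that a species holds: one D.D.J or D2 counts as two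
- for a step with 2 of a species take k times the square, and two of it per event
- "hardly changes" means that all values lie within two and a half points (for a concentration: within two and a half percent of the largest)
- run time (alpha): 2.5 min

* amount of D.J at the end, in percent of the D charged for alpha, epsilon, theta, gamma, in this order
* how that number moves from the first to the last of them (rises all the way / falls, then rises / rises, then falls / hardly changes / falls all the way)

Both roads have D and J in their rates, so D cancels from the ratio of their rates: Q made per D.J made is the second constant times J over the first. Count J in D-charges. That ratio is then J times the selectivity factor, here 2.95, the Q made per D.J made while J stands at one D-charge.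

Take gamma. J starts at 4.00 charges, and with two J per Q its floor is about 2.00. Even at that floor D has a half-life by the two roads of 0.475 min, shorter than the 2.50 min run, so gamma is a late-end flask.

My first way takes J midway, at 3.00 charges. The ratio is then 8.86, and the road to D.J takes an estimated 10.1% of the D charged. My second way follows J's own book, one J per D.J and two per Q, and integrates the ratio over J's whole fall with no midpoint. That gives 10.3%. The two part by 0.20 percentage points, so the midpoint guess costs little, though both rest on the same ratio.

Not all of this stays D.J in gamma. The exchange with L has a relaxation half-life of 1.15 min, shorter than the 2.50 min run, and at balance 75.2% of the pair is D.J. So I expect gamma's D.J between 7.73% and 10.3%.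

At the early end the clock counts. The starting rate held through alpha gives 13.2%, a ceiling on what is made while J falls, and this line grows with the J charge while the late share shrinks with it. Joining the two ends, I commit to a row that rises, then falls, and I leave the middle values open.

The forecast gave 6.1%, 8.8%, 11.3%, 8.6%, rises, then falls, holding that “the D.J yield peaks near 0.4 M”.

The flask gives 5.91%, 9.03%, 11.4%, 8.13%, rises, then falls, with gamma's D.J inside my bracket. At the end of gamma, Q at 89.0% stands to D.J 8.13%, L 1.75% and D.D.J 0.544% (taken at 0.5 of its percentage, one of its two D having come through D.J) as 8.77 to one, against 8.86 reckoned. In alpha, S times the J midway between charge and simulated end, 0.372 charges, gives 1.10, and the same count of Q 8.72% against D.J 5.91%, L 0.962% and D.D.J 2.57% reads 1.07.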